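**Remark on the chemistry:** meridianin F has no stereocentre, no stereogenic axis and no configured double bond. It is achiral, so the "single enantiomer" is fixed by constitution alone. The alkene geometries drawn for 7, 8, 10 and 11 are the expected ones, and they vanish in the product.

Locants used throughout:
- Indole: N1, C2, C3, C3a, C4–C7, C7a.
- Pyrimidine: N1', C2', N3', C4', C5', C6'.

## Analysis of the target

Meridianin F is a flat, fully aromatic biheteroaryl. A 1H-indole (benzene ring C3a–C4–C5–C6–C7–C7a fused to the pyrrole ring N1–C2–C3–C3a–C7a) is joined through C3 to C4' of a 2-aminopyrimidine (N1'–C2'(NH2)–N3'–C4'–C5'–C6'). There is no stereocentre and the C3–C4' bond rotates freely, so the whole problem is one of constitution and chemoselectivity.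

The sensitive groups are three:
- the vicinal C5–Br and C6–Br bonds, which are attacked by Pd(0), catalytic hydrogenation and halogen–metal exchange;
- the free N1–H, which amide acetals methylate;
- the C2'–NH2 group, which binds metals and activates C5' towards electrophiles.

The first difficulty is the 5,6-dibromo pattern. It cannot be written onto a finished indole or onto the finished alkaloid, because electrophiles go first to C3/C2 and to C5'. Both bromines must therefore arrive with the benzene ring, and the ring construction itself must fix their place relative to N1 and C3. The second difficulty is the C3–C4' bond, whose obvious construction by cross-coupling collides with the two aryl bromides.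

The feature exploited here is the unbroken five-carbon path C2–C3–C4'–C5'–C6' that runs through both hetero rings. Its ends C2–H and C6'–H are nitrogen-bound carbons at the formyl oxidation level, its centre C4' is at the ketone level, and C3 and C5' are the α-carbons of that ketone. The path is thus a doubly aminomethylenated acetone, a cross-conjugated bis(enaminone) hung on the arene at C3a. Both hetero rings then need only three C–N condensations: N1 from an ortho nitro group, and N1'/N3' from a guanidine.

## Retrosynthetic reasoning

**Both hetero rings are cut at once (12 ⇒ 8 + 9).**
- The bonds cut are N1–C2 of the pyrrole ring and N1'–C6' and N3'–C4' of the pyrimidine ring.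
- All three are C–N bonds to carbons at the carbonyl oxidation level. Cutting them unravels two aromatic rings into one acyclic C5 chain on a monocyclic nitroarene, 8.
- The C3–C4' bond is left intact, so no biaryl coupling is needed in the presence of two C–Br bonds.
- The forward reaction has to reduce the nitro group of 8 to the aniline 10 without touching the bromines.
- 10 must then close onto the proximal enaminone arm only, giving 11, and 9 must consume the single arm that is left.
- The order matters. Offered to 8 itself, 9 would face two competing 1,3-dielectrophiles and a 1,5-dielectrophile.

**The two formyl-level carbons (8 ⇒ 5 + two equivalents of 6).**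
- The bonds cut are C2=C3 and C5'=C6'.
- Both flanks of the ketone in 5 are C–H acidic, so one C1 reagent installs both carbons in one flask, by way of 7.
- At this stage N1 is still a nitro group. There is no N–H for 6 to methylate, and the route needs no protecting group.

**The aryl–chain bond (5 ⇒ 2 + 3).**
- The bond cut is C3–C3a.
- It is made by nucleophilic aromatic substitution of the fluorine ortho to the nitro group in 2 by the enolate of 3, giving 4. One acetyl group is then lost.
- The cut is placed here because the F/NO2 pair fixes where C3a and C7a lie relative to the two bromines, and no metal is involved.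
- The C3–C4' bond of the target is simply bought as a CH2–C(=O) bond of 3.
- Because 3 is symmetric, loss of either acetyl group of 4 gives the same ketone 5.

**The nitrogen on the arene (2 ⇒ 1).**
- The bond cut is C7a–N.
- Nitration of 1 is steered by fluorine. Its para position is blocked, and one ortho position is wedged between two halogens.
- The remaining position is also para to a bromine, which gives exactly the 1,2,4,5-pattern that is required.

## Alternatives that were turned down

**Alternative 1:** (the textbook route) Only the pyrimidine ring is cut (N1'–C6', N3'–C4'), on an indole that is already complete.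
- Forward: 5,6-dibromo-1H-indole A1 is acetylated at C3, sulfonylated at N1 and condensed with 6 to the N-tosyl enaminone A2. A2 is then closed with 9, with loss of the sulfonyl group.
- This leaves the real problem untouched. A1 cannot be had by brominating indole, since the pyrrole carbons react first. It needs its own ring synthesis or a block–brominate–unblock sequence before the four steps even begin.
- N1–H must be masked only because 6 would methylate it.
- The acylation has to be forced onto a ring system that two bromines deactivate.
- Every step makes one bond or moves one protecting group, so the step count is roughly twice that of the chosen route.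

**Alternative 2:** The biaryl bond C3–C4' is cut.
- Forward: Suzuki–Miyaura coupling of 5,6-dibromo-3-(pinacolboryl)-1-tosylindole A3 with 4-chloropyrimidin-2-amine A4, then removal of the sulfonyl group.
- A3 carries a C–B bond and two C–Br bonds in one molecule. A Pd(0) catalyst active enough to insert into the C–Cl bond of A4, which the amino group makes electron-richer, will also insert into C5–Br and C6–Br. Head-to-tail oligomerisation then competes.
- Making A3 needs C3-halogenation and borylation that tell one halogen from two others. 3-Indolylboronates also protodeboronate readily.
- The route still starts from A1 and adds a protect/deprotect pair.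

**Alternative 3:** C3–C3a and N1–C2 are cut, as in a Fischer indole synthesis.
- Forward: (3,4-dibromophenyl)hydrazine A5 and (2-aminopyrimidin-4-yl)acetaldehyde A6 give the hydrazone A7. Under acid, A7 undergoes the [3,3]-sigmatropic shift and loses ammonia.
- The bromine meta to the hydrazine nitrogen makes the two ortho carbons unequal, and nothing in A7 decides between them, so the 5,6-pattern is not secured.
- The electron-poor aryl ring slows the sigmatropic step. The basic aminopyrimidine takes up the acid.
- A6 is an enolisable heteroarylacetaldehyde that self-condenses and needs several steps of its own.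

Key step: step 4

## Route

Step 1
Reactants: 1 1,2-dibromo-4-fluorobenzene
Product: 2 1,2-dibromo-4-fluoro-5-nitrobenzene
Conditions: fuming HNO3, conc. H2SO4, 0 °C to rt
Reagents that add atoms: nitric acid, O[N+](=O)[O-]
Why: Electrophilic aromatic nitration directed by fluorine: its para position carries bromine and the ortho position C3 is wedged between F and Br, so attack should fall on C5, which is also para to C2–Br. The three halogens and the new nitro group make a second nitration unlikely.

Step 2
Reactants: 2 1,2-dibromo-4-fluoro-5-nitrobenzene; 3 pentane-2,4-dione (acetylacetone)
Product: 5 1-(4,5-dibromo-2-nitrophenyl)propan-2-one, via aryl diketone 4 (not isolated)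
Conditions: K2CO3, DMSO, 60 °C; then H2O, 90 °C; acidic work-up
Reagents that add atoms: none
Why: SNAr of the soft diketone enolate at the carbon bearing fluorine ortho to NO2; addition is rate-determining, so fluoride is replaced far faster than the bromide para to NO2, and the enolate of 4 shuts the ring down against a second attack. Aqueous carbonate then cleaves one acetyl group by a retro-Claisen reaction, eased by the 2-nitrobenzyl-stabilised leaving carbanion, and the symmetry of 3 allows only one ketone.

Step 3
Reactants: 5 1-(4,5-dibromo-2-nitrophenyl)propan-2-one; 6 N,N-dimethylformamide dimethyl acetal (two equivalents enter the product)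
Product: 8 (1E,4E)-2-(4,5-dibromo-2-nitrophenyl)-1,5-bis(dimethylamino)penta-1,4-dien-3-one, via mono-enaminone 7 (not isolated)
Conditions: 6 (excess), DMF, 120 °C, MeOH distilled off
Reagents that add atoms: none
Why: Double aminomethylenation of a ketone with an amide acetal, the reaction type that turns arylacetones and dibenzyl ketones into bis(enaminones) on the way to 4-pyridones. The doubly activated benzylic CH2 condenses first (7), the acetyl CH3 follows under forcing conditions, and removal of methanol drives both equilibria. The geometry of the push–pull alkenes is of no consequence.

Step 4
Reactants: 8 (1E,4E)-2-(4,5-dibromo-2-nitrophenyl)-1,5-bis(dimethylamino)penta-1,4-dien-3-one; 9 guanidine hydrochloride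
Product: 12 meridianin F (4-(5,6-dibromo-1H-indol-3-yl)pyrimidin-2-amine), via amino bis-enaminone 10 (not isolated), via indolyl enaminone 11 (not isolated)
Conditions: Na2S2O4, 2-methoxyethanol/H2O, 70 °C; then 9, K2CO3, H2O distilled off, reflux (same flask)
Reagents that add atoms: none
Why: Dithionite reduces the nitro group of 8 by stepwise electron transfer and leaves both C–Br bonds and the push–pull alkenes alone, giving aniline 10. In the hydrogensulfite-buffered medium the proximal arm is O-protonated to a vinylogous amidinium ion, the new NH2 adds to its CH=N+Me2 carbon (future C2) and dimethylamine leaves, so the pyrrole ring N1–C2–C3–C3a–C7a closes by 5-exo-trig attack on the iminium carbon (formally 5-endo on the C=C bond) and aromatises to 11. This is the reductive cyclisation of an α-(2-nitroaryl) enaminone, the acyl variant of the Leimgruber–Batcho indole synthesis. Guanidine, freed from 9 by K2CO3, then replaces the NMe2 group at the distal carbon (future C6') by conjugate addition–elimination, and its second nitrogen closes the pyrimidine ring by 6-exo-trig attack on the ketone (future C4') with loss of water, the Bredereck-type enaminone–guanidine condensation. The first stage needs site selectivity: the aniline nitrogen reaches the proximal CH through a five-membered transition state but the distal CH only through a seven-membered one, and the ketone carbon, also within five-ring reach, is deactivated by two vinylogous amide donors and would lead only to a non-aromatic 3H-indole. The second stage needs guanidine to meet a single 1,3-dielectrophile, which is why 9 is added after the reduction: in 11 the proximal arm is locked into the aromatic pyrrole ring. No stereocentre is formed and the alkene geometries of 8 are erased. One flask thus makes three C–N bonds and both hetero rings, needs no N–H protection because N1–H appears only after 6 is gone, and sets dimethylamine free only once the arene has lost its nitro activation, so the bromine para to it is not displaced.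

## Compound list

1 | 1,2-dibromo-4-fluorobenzene | Fc1ccc(Br)c(Br)c1 | starting material
2 | 1,2-dibromo-4-fluoro-5-nitrobenzene | O=[N+]([O-])c1cc(Br)c(Br)cc1F | intermediate
3 | pentane-2,4-dione (acetylacetone) | CC(=O)CC(C)=O | starting material
4 | 3-(4,5-dibromo-2-nitrophenyl)pentane-2,4-dione | CC(=O)C(C(C)=O)c1cc(Br)c(Br)cc1[N+](=O)[O-] | intermediate
5 | 1-(4,5-dibromo-2-nitrophenyl)propan-2-one | CC(=O)Cc1cc(Br)c(Br)cc1[N+](=O)[O-] | intermediate
6 | N,N-dimethylformamide dimethyl acetal | COC(OC)N(C)C | starting material
7 | (E)-3-(4,5-dibromo-2-nitrophenyl)-4-(dimethylamino)but-3-en-2-one | CC(=O)/C(=C/N(C)C)c1cc(Br)c(Br)cc1[N+](=O)[O-] | intermediate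
8 | (1E,4E)-2-(4,5-dibromo-2-nitrophenyl)-1,5-bis(dimethylamino)penta-1,4-dien-3-one | CN(C)/C=C/C(=O)/C(=C/N(C)C)c1cc(Br)c(Br)cc1[N+](=O)[O-] | intermediate
9 | guanidine hydrochloride | Cl.NC(N)=N | starting material
10 | (1E,4E)-2-(2-amino-4,5-dibromophenyl)-1,5-bis(dimethylamino)penta-1,4-dien-3-one | CN(C)/C=C/C(=O)/C(=C/N(C)C)c1cc(Br)c(Br)cc1N | intermediate
11 | (E)-1-(5,6-dibromo-1H-indol-3-yl)-3-(dimethylamino)prop-2-en-1-one | CN(C)/C=C/C(=O)c1c[nH]c2cc(Br)c(Br)cc12 | intermediate
12 | meridianin F, 4-(5,6-dibromo-1H-indol-3-yl)pyrimidin-2-amine (achiral) | Nc1nccc(-c2c[nH]c3cc(Br)c(Br)cc23)n1 | target

## Step count and least certain steps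

Total step count: 4. Longest linear sequence: 4 (1 → 2 → 5 → 8 → 12). No protecting group and no transition metal is used.

**Step 4 (key step).**
- The most likely failure is interception of the reduction at the hydroxylamine level. The proximal enaminone carbon is so electrophilic that ring closure may outrun the last two-electron reduction and leave oxygen on N1.
- The second danger lies in the hot aqueous carbonate of the second stage. The distal arm may be hydrolysed and lost by retro-Claisen deformylation before guanidine has condensed. Deprotonation of N1–H also damps the ketone and slows the condensation.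
- Fallback: the two rings are built one after the other, and the distal carbon is added only once the indole exists.
- It sets out from 5. One equivalent of 6 at 80 °C stops at the mono-enaminone 7, which is isolated.
- Iron powder in hot acetic acid takes nitro and N-hydroxy stages through to the amine level. It should give 1-(5,6-dibromo-1H-indol-3-yl)ethanone F1.
- Aminomethylenation of the acetyl group of F1 with tert-butoxybis(dimethylamino)methane, which has no O-methyl group to pass on to N1–H, comes back to the route at 11, now isolated.
- 11 is then condensed with 9 and K2CO3 in anhydrous 2-methoxyethanol to 12.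

**Step 3.**
- The condensation may stall after the first aminomethylenation, because the acetyl CH3 of 7 belongs to a vinylogous amide and is only weakly acidic.
- The long heating that the second condensation needs invites displacement of the bromine para to the nitro group by methoxide or dimethylamine.
- Fallback: the distal carbon is introduced by kinetic enolate chemistry at low temperature, and the chain is stored as a γ-pyrone.
- It sets out from 7, isolated as above. LiHMDS in THF at −78 °C, then ethyl formate, should give (4E)-4-(4,5-dibromo-2-nitrophenyl)-5-(dimethylamino)-3-oxopent-4-enal F2.
- Acid closes F2, by addition of the enol oxygen to the aminomethylene carbon and loss of the amine, to 3-(4,5-dibromo-2-nitrophenyl)-4H-pyran-4-one F3.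
- F3 takes the place of 8 under the conditions of step 4. Reduction gives 3-(2-amino-4,5-dibromophenyl)-4H-pyran-4-one F4.
- The amino group of F4 opens the pyrone at its C2 (ring opening and ring closure) to 3-(5,6-dibromo-1H-indol-3-yl)-3-oxopropanal F5.
- Condensation of F5 with 9 comes back to the route at 12.

**Step 2.**
- C-arylation by the hindered, weakly nucleophilic diketone enolate may be slow. That leaves room for O-arylation and for attack at the bromine para to the nitro group.
- In the hot aqueous stage the benzylic carbanion of 5 may condense onto the neighbouring nitro group.
- Fallback: the acetyl group is introduced by decarboxylative acylation instead of being carried in by the nucleophile.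
- It sets out from 2. Dimethyl malonate and K2CO3 in DMF should give dimethyl 2-(4,5-dibromo-2-nitrophenyl)malonate F6.
- Aqueous HCl in acetic acid at reflux hydrolyses and decarboxylates F6 to (4,5-dibromo-2-nitrophenyl)acetic acid F7.
- A Dakin–West-type reaction of F7 with acetic anhydride and 1-methylimidazole comes back to the route at 5.

## Further compounds

F1 | step 4 | 1-(5,6-dibromo-1H-indol-3-yl)ethanone | CC(=O)c1c[nH]c2cc(Br)c(Br)cc12
F2 | step 3 | (4E)-4-(4,5-dibromo-2-nitrophenyl)-5-(dimethylamino)-3-oxopent-4-enal | O=CCC(=O)/C(=C/N(C)C)c1cc(Br)c(Br)cc1[N+](=O)[O-]
F3 | step 3 | 3-(4,5-dibromo-2-nitrophenyl)-4H-pyran-4-one | O=c1ccocc1-c1cc(Br)c(Br)cc1[N+](=O)[O-]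
F4 | step 3 | 3-(2-amino-4,5-dibromophenyl)-4H-pyran-4-one | O=c1ccocc1-c1cc(Br)c(Br)cc1N
F5 | step 3 | 3-(5,6-dibromo-1H-indol-3-yl)-3-oxopropanal | O=CCC(=O)c1c[nH]c2cc(Br)c(Br)cc12
F6 | step 2 | dimethyl 2-(4,5-dibromo-2-nitrophenyl)malonate | COC(=O)C(C(=O)OC)c1cc(Br)c(Br)cc1[N+](=O)[O-]
F7 | step 2 | (4,5-dibromo-2-nitrophenyl)acetic acid | OC(=O)Cc1cc(Br)c(Br)cc1[N+](=O)[O-]
A1 | alternative 1 | 5,6-dibromo-1H-indole | Brc1cc2cc[nH]c2cc1Br
A2 | alternative 1 | (E)-1-(5,6-dibromo-1-tosyl-1H-indol-3-yl)-3-(dimethylamino)prop-2-en-1-one | CN(C)/C=C/C(=O)c1cn(S(=O)(=O)c2ccc(C)cc2)c2cc(Br)c(Br)cc12
A3 | alternative 2 | 5,6-dibromo-3-(4,4,5,5-tetramethyl-1,3,2-dioxaborolan-2-yl)-1-tosyl-1H-indole | Cc1ccc(cc1)S(=O)(=O)n1cc(B2OC(C)(C)C(C)(C)O2)c2cc(Br)c(Br)cc21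
A4 | alternative 2 | 4-chloropyrimidin-2-amine | Nc1nccc(Cl)n1
A5 | alternative 3 | (3,4-dibromophenyl)hydrazine | NNc1ccc(Br)c(Br)c1
A6 | alternative 3 | (2-aminopyrimidin-4-yl)acetaldehyde | Nc1nccc(CC=O)n1
A7 | alternative 3 | (E)-(2-aminopyrimidin-4-yl)acetaldehyde (3,4-dibromophenyl)hydrazone | Nc1nccc(C/C=N/Nc2ccc(Br)c(Br)c2)n1
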